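**Strategy.** Ring atoms are numbered C1 (bears CO2Me), C2 (vinyl CH), C3 (OAc), C4, C5, C6. The cyclohexene is cut across C1=C2 and C3–C4, so that C2–C3 becomes a protected glycolaldehyde and C4–C5–C6–C1 a phosphonate aldehyde. The key step exploits the C3–O/C4–O aldol pattern beside the C1=C2 enoate of the ring. An L-proline cross-aldol joins C3 to C4 and sets both stereocentres, matched with a catalyst-made C5 centre. Base then closes the six-membered ring by intramolecular Horner–Wadsworth–Emmons olefination (C1=C2), in which both phosphonate epimers converge. C5 is carried in the epimeric, all-cis configuration and corrected when its ester is installed by Mitsunobu inversion.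

Key step: step 2

Assumption: (R)-2-methylbutanoic acid and (S)-3-methylpentanoic acid are bought as single enantiomers, as are both aldehydes and trimethyl 2-phosphonoacrylate.

**Step 1**
Reactants: 1 benzyloxyacetaldehyde; 2 methyl 2-(dimethoxyphosphoryl)acrylate
Product: 3 methyl (4S)-4-(benzyloxy)-2-(dimethoxyphosphoryl)-5-oxopentanoate (both epimers at C2)
Conditions: (R)-α,α-diphenylprolinol trimethylsilyl ether (10 mol%), PhCO2H (10 mol%), CH2Cl2, 0 °C → rt
Reagents that add atoms: none
Why: Enamine-catalysed Michael addition of an aldehyde to an α-phosphonoacrylate, in which the E-enamine is attacked on the face remote from the diphenyl(silyloxy)methyl group, so the (R)-catalyst should give the (S)-configured C–OBn centre (future C5), while the phosphonate carbon forms as an irrelevant epimer mixture.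

**Step 2**
Reactants: 3 methyl (4S)-4-(benzyloxy)-2-(dimethoxyphosphoryl)-5-oxopentanoate; 4 (tert-butyldimethylsilyloxy)acetaldehyde
Product: 6 methyl (3R,4S,5S)-5-(benzyloxy)-3-[(tert-butyldimethylsilyl)oxy]-4-hydroxycyclohex-1-ene-1-carboxylate, via acyclic anti-aldol adduct 5 (not isolated)
Conditions: L-proline (20 mol%), DMF, 4 °C, slow addition of 4 (syringe pump); then dilution with MeCN, LiCl, iPr2NEt, 0 °C → rt
Reagents that add atoms: none
Why: L-proline converts unbranched 4 into its anti-E-enamine, which adds to the aldehyde of α-branched 3 (a poor donor) through the carboxylic-acid-hydrogen-bonded chair-like transition state to give anti-aldol 5; the closest known reaction type is the proline-catalysed cross-aldol of α-oxyaldehydes. C3 and C4 are set by the catalyst (re face of the acceptor carbonyl, anti relationship), and the (S)-benzyloxy centre at C5 reinforces this through polar 1,2-induction (nucleophile anti to the C–O bond), so the pair is matched and should give the 3,4-anti/4,5-anti array that becomes all-cis in the ring. LiCl/iPr2NEt then deprotonates the phosphonoacetate carbon, which adds to the new aldehyde in a 6-exo-trig closure and expels dimethyl phosphate (intramolecular Horner–Wadsworth–Emmons olefination), forming C1=C2 and erasing the phosphonate stereocentre so that both epimers of 3 converge. The step needs cross- over homo-aldol of 4, secured by slow addition of 4 to the electrophilic α-alkoxy aldehyde, and intra- over intermolecular olefination, secured by six-ring formation at high dilution. The mild amine base should avoid retro-aldol, C3 epimerisation and silyl migration to the free C4 hydroxyl.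

**Step 3**
Reactants: 6 methyl (3R,4S,5S)-5-(benzyloxy)-3-[(tert-butyldimethylsilyl)oxy]-4-hydroxycyclohex-1-ene-1-carboxylate; 7 (R)-2-methylbutanoic acid
Product: 8 methyl (3R,4S,5S)-5-(benzyloxy)-3-[(tert-butyldimethylsilyl)oxy]-4-{[(2R)-2-methylbutanoyl]oxy}cyclohex-1-ene-1-carboxylate
Conditions: DCC, DMAP (cat.), CH2Cl2, 0 °C → rt
Reagents that add atoms: none
Why: Steglich esterification of the only free hydroxyl (C4), with catalytic DMAP at low temperature to keep the α-stereocentre of the acid intact; no ring stereocentre is touched.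

**Step 4**
Reactants: 8 methyl (3R,4S,5S)-5-(benzyloxy)-3-[(tert-butyldimethylsilyl)oxy]-4-{[(2R)-2-methylbutanoyl]oxy}cyclohex-1-ene-1-carboxylate
Product: 10 methyl (3R,4S,5S)-3-acetoxy-5-(benzyloxy)-4-{[(2R)-2-methylbutanoyl]oxy}cyclohex-1-ene-1-carboxylate, via C3 alcohol 9 (not isolated)
Conditions: HF·pyridine, pyridine, THF, 0 °C → rt; then Ac2O (excess), DMAP (cat.), rt
Reagents that add atoms: acetic anhydride CC(=O)OC(C)=O
Why: Buffered acidic fluoride desilylation frees the allylic C3 hydroxyl without acyl migration from O4, and DMAP-catalysed acetylation in the same flask caps it at once (silyl ether cleavage followed by acylation), with retention at C3.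

**Step 5**
Reactants: 10 methyl (3R,4S,5S)-3-acetoxy-5-(benzyloxy)-4-{[(2R)-2-methylbutanoyl]oxy}cyclohex-1-ene-1-carboxylate
Product: 11 methyl (3R,4S,5S)-3-acetoxy-5-hydroxy-4-{[(2R)-2-methylbutanoyl]oxy}cyclohex-1-ene-1-carboxylate
Conditions: BCl3, pentamethylbenzene, CH2Cl2, −78 °C; MeOH quench
Reagents that add atoms: none
Why: Lewis-acid debenzylation with a non-basic cation scavenger, which should cleave the benzyl ether at −78 °C while the esters, the enoate and the electron-poor allylic acetate are not ionised and the C1=C2 bond, which hydrogenolysis would reduce, is untouched.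

**Step 6**
Reactants: 11 methyl (3R,4S,5S)-3-acetoxy-5-hydroxy-4-{[(2R)-2-methylbutanoyl]oxy}cyclohex-1-ene-1-carboxylate; 12 (S)-3-methylpentanoic acid
Product: 13 methyl (3R,4S,5R)-3-acetoxy-4-{[(2R)-2-methylbutanoyl]oxy}-5-{[(3S)-3-methylpentanoyl]oxy}cyclohex-1-ene-1-carboxylate (target)
Conditions: PPh3, DIAD, toluene, 0 °C → rt
Reagents that add atoms: none
Why: Mitsunobu esterification, in which the carboxylate displaces the C5 oxyphosphonium by SN2 from the unsubstituted ring face, inverting (5S) to the required (5R); the cis C4 ester lies on the leaving-group face and cannot participate.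

**Compound list**
1 | benzyloxyacetaldehyde | O=CCOCc1ccccc1 | starting material
2 | methyl 2-(dimethoxyphosphoryl)acrylate (trimethyl 2-phosphonoacrylate) | C=C(C(=O)OC)P(=O)(OC)OC | starting material
3 | methyl (4S)-4-(benzyloxy)-2-(dimethoxyphosphoryl)-5-oxopentanoate, both epimers at C2 | O=C[C@@H](OCc1ccccc1)CC(P(=O)(OC)OC)C(=O)OC | intermediate
4 | (tert-butyldimethylsilyloxy)acetaldehyde | O=CCO[Si](C)(C)C(C)(C)C | starting material
5 | methyl (4S,5S,6S)-4-(benzyloxy)-6-[(tert-butyldimethylsilyl)oxy]-2-(dimethoxyphosphoryl)-5-hydroxy-7-oxoheptanoate, both epimers at C2 | O=C[C@@H](O[Si](C)(C)C(C)(C)C)[C@@H](O)[C@@H](OCc1ccccc1)CC(P(=O)(OC)OC)C(=O)OC | intermediate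
6 | methyl (3R,4S,5S)-5-(benzyloxy)-3-[(tert-butyldimethylsilyl)oxy]-4-hydroxycyclohex-1-ene-1-carboxylate | COC(=O)C1=C[C@@H](O[Si](C)(C)C(C)(C)C)[C@@H](O)[C@@H](OCc2ccccc2)C1 | intermediate
7 | (R)-2-methylbutanoic acid | CC[C@@H](C)C(=O)O | starting material
8 | methyl (3R,4S,5S)-5-(benzyloxy)-3-[(tert-butyldimethylsilyl)oxy]-4-{[(2R)-2-methylbutanoyl]oxy}cyclohex-1-ene-1-carboxylate | COC(=O)C1=C[C@@H](O[Si](C)(C)C(C)(C)C)[C@@H](OC(=O)[C@H](C)CC)[C@@H](OCc2ccccc2)C1 | intermediate
9 | methyl (3R,4R,5S)-5-(benzyloxy)-3-hydroxy-4-{[(2R)-2-methylbutanoyl]oxy}cyclohex-1-ene-1-carboxylate | COC(=O)C1=C[C@@H](O)[C@@H](OC(=O)[C@H](C)CC)[C@@H](OCc2ccccc2)C1 | intermediate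
10 | methyl (3R,4S,5S)-3-acetoxy-5-(benzyloxy)-4-{[(2R)-2-methylbutanoyl]oxy}cyclohex-1-ene-1-carboxylate | COC(=O)C1=C[C@@H](OC(C)=O)[C@@H](OC(=O)[C@H](C)CC)[C@@H](OCc2ccccc2)C1 | intermediate
11 | methyl (3R,4S,5S)-3-acetoxy-5-hydroxy-4-{[(2R)-2-methylbutanoyl]oxy}cyclohex-1-ene-1-carboxylate | COC(=O)C1=C[C@@H](OC(C)=O)[C@@H](OC(=O)[C@H](C)CC)[C@@H](O)C1 | intermediate
12 | (S)-3-methylpentanoic acid | CC[C@H](C)CC(=O)O | starting material
13 | methyl (3R,4S,5R)-3-acetoxy-4-{[(2R)-2-methylbutanoyl]oxy}-5-{[(3S)-3-methylpentanoyl]oxy}cyclohex-1-ene-1-carboxylate | CC[C@H](C)CC(=O)O[C@@H]1CC(C(=O)OC)=C[C@@H](OC(C)=O)[C@H]1OC(=O)[C@H](C)CC | target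

Total step count: 6. Longest linear sequence: 6 steps (1/2 → 3 → 6 → 8 → 10 → 11 → 13).

**Steps most likely to fail**

Step 2. The cross-aldol may lose to homo-aldol of the donor, the anti/matched selectivity may erode, or intermolecular olefination may compete with ring closure.

Step 6. The Mitsunobu reaction may suffer elimination towards the conjugated diene or incomplete inversion with the weakly acidic aliphatic acid. Fallback, setting out from 11 and returning at 13: 11 is converted with Tf2O/pyridine (CH2Cl2, −20 °C) into methyl (3R,4R,5S)-3-acetoxy-4-{[(2R)-2-methylbutanoyl]oxy}-5-{[(trifluoromethyl)sulfonyl]oxy}cyclohex-1-ene-1-carboxylate F1. This is displaced with inversion by cesium (3S)-3-methylpentanoate F2 (made from 12 and Cs2CO3; 18-crown-6, toluene, rt), as in carbohydrate triflate epimerisations beside ester groups, to give 13.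

Step 5. The Lewis acid may ionise the allylic acetate or promote acyl migration from O4 to the freed O5 during debenzylation. Fallback, setting out from 10 and returning at 11: oxidative single-electron debenzylation with DDQ under visible-light irradiation in wet CH2Cl2, which proceeds through the benzylic oxocarbenium ion under neutral conditions and makes no new numbered compound.

**Further compounds**
F1 | step 6 | methyl (3R,4R,5S)-3-acetoxy-4-{[(2R)-2-methylbutanoyl]oxy}-5-{[(trifluoromethyl)sulfonyl]oxy}cyclohex-1-ene-1-carboxylate | COC(=O)C1=C[C@@H](OC(C)=O)[C@@H](OC(=O)[C@H](C)CC)[C@@H](OS(=O)(=O)C(F)(F)F)C1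
F2 | step 6 | cesium (3S)-3-methylpentanoate | [Cs+].CC[C@H](C)CC(=O)[O-]
F0 | step 5 | none | none
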